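The flavanone is cut at the two bonds around C3 of ring C, C3–OMe and C2–C3. A ring A diazoketone, methanol and a ring B aldehyde are joined in one operation by carbene/oxonium-ylide aldol trapping under Rh2(OAc)4 and a chiral phosphoric acid; this exploits the methoxy-bearing C3 lying between the C4 ketone and the C2 carbinol carbon and sets both stereocenters. The precursor is a 2-diazo-1-arylethanone whose ring A carries the future O1 as a silyl ether, used with 2,5-bis(benzyloxy)-4-methoxybenzaldehyde. Ring C is then closed at O1–C2 by Mitsunobu etherification with inversion, under neutral conditions that spare the aldol, and hydrogenolysis frees the two phenols.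

Key step: step 5

Design remark: ring A brings its ortho oxygen (the later O1) as a silyl ether and not as a halogen, because closing ring C by aryl etherification would put the β-hydroxy ketone under alkoxide conditions that invite retro-aldol cleavage. The carbinol is therefore made 3S and inverted in the closure.

Assumption: one enantiomer of TRIP, 3,3'-bis(2,4,6-triisopropylphenyl)-1,1'-binaphthyl-2,2'-diyl hydrogen phosphate, is taken to deliver the 2R,3S adduct; that enantiomer would be chosen by trial.

Step 1
Reactants: 1 1-(6-hydroxy-2,3,4-trimethoxyphenyl)ethanone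
Product: 2 1-[2,3,4-trimethoxy-6-(triisopropylsilyloxy)phenyl]ethanone
Conditions: iPr3SiCl, imidazole, DMF, 40 °C
Reagents that add atoms: chlorotriisopropylsilane, CC(C)[Si](Cl)(C(C)C)C(C)C
Why: O-silylation of a phenol with a silyl chloride and imidazole, warmed gently because the hydroxyl is hydrogen-bonded to the ketone; the bulky, weakly donating silyl ether is chosen to survive the amide base and the carbene chemistry ahead and to leave under buffered fluoride.

Step 2
Reactants: 2 1-[2,3,4-trimethoxy-6-(triisopropylsilyloxy)phenyl]ethanone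
Product: 4 2-diazo-1-[2,3,4-trimethoxy-6-(triisopropylsilyloxy)phenyl]ethanone, via trifluoroacetyl diketone 3 (not isolated)
Conditions: LiN(SiMe3)2, THF, −78 °C, then CF3CO2CH2CF3; dilute HCl work-up; MsN3, Et3N, H2O, MeCN, rt
Reagents that add atoms: methanesulfonyl azide, CS(=O)(=O)N=[N+]=[N-]; 2,2,2-trifluoroethyl trifluoroacetate, O=C(OCC(F)(F)F)C(F)(F)F (its acyl group is present in 3 only)
Why: Detrifluoroacetylative diazo transfer, a deacylative form of the Regitz diazo transfer, in which the kinetic lithium enolate of the methyl ketone is C-trifluoroacetylated to 3, whose activated methylene takes the diazo group from the sulfonyl azide while the trifluoroacetyl group leaves as the N-acylsulfonamide; the sequence is routine for aryl methyl ketones.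

Step 3
Reactants: 5 2-methoxybenzene-1,4-diol (2-methoxyhydroquinone)
Product: 6 1,4-bis(benzyloxy)-2-methoxybenzene
Conditions: BnBr, K2CO3, DMF, rt, under N2
Reagents that add atoms: benzyl bromide, BrCc1ccccc1
Why: Williamson etherification of both phenols with a reactive benzylic halide and carbonate base, run with exclusion of air because the hydroquinone dianion is easily oxidised.

Step 4
Reactants: 6 1,4-bis(benzyloxy)-2-methoxybenzene
Product: 8 2,5-bis(benzyloxy)-4-methoxybenzaldehyde, via aryl iminium chloride 7 (not isolated)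
Conditions: POCl3, DMF, 0 °C to 70 °C; then ice-water
Reagents that add atoms: N,N-dimethylformamide, CN(C)C=O; water, O; phosphoryl chloride, O=P(Cl)(Cl)Cl (chloride counter-ion of 7 only)
Why: Vilsmeier–Haack formylation, in which the chloroiminium ion attacks the position para to the methoxy group and ortho to a benzyloxy group, the only site activated by two alkoxy groups and not flanked on both sides (as in the formylation of 1,2,4-trimethoxybenzene), and water then hydrolyses iminium salt 7.

Step 5
Reactants: 4 2-diazo-1-[2,3,4-trimethoxy-6-(triisopropylsilyloxy)phenyl]ethanone; 8 2,5-bis(benzyloxy)-4-methoxybenzaldehyde (2 equiv); 9 methanol (1.2 equiv)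
Product: 10 (2R,3S)-3-[2,5-bis(benzyloxy)-4-methoxyphenyl]-3-hydroxy-2-methoxy-1-[2,3,4-trimethoxy-6-(triisopropylsilyloxy)phenyl]propan-1-one
Conditions: Rh2(OAc)4 (2 mol%), TRIP (10 mol%, enantiomer giving 10), 4 Å MS, CH2Cl2, 0 °C, slow addition of 4
Reagents that add atoms: none
Why: Rh2(OAc)4 expels N2 from 4 and methanol adds to the electrophilic ketocarbene (C3–OMe), giving a protic oxonium ylide that acts as the enol of the α-methoxy ketone and adds through carbon to the acid-bound aldehyde 8 (C2–C3) before its 1,2-proton shift can lead to the plain O–H insertion product. The closest known reaction type is the dirhodium and chiral Brønsted acid co-catalysed three-component coupling of diazo carbonyl compounds, alcohols and aldehydes or imines through oxonium ylide trapping, used here with a terminal aryl diazoketone and methanol. No ring is closed. Both stereocenters arise in the C–C bond-forming transition state and are set by the chiral phosphoric acid, which binds the ylide O–H at its P=O and the aldehyde carbonyl at its P–OH so that one enol face meets one aldehyde face, 2R at the methoxy carbon (flavanone C3) and 3S at the carbinol (flavanone C2, inverted later). The step needs capture by the aldehyde to outrun the proton shift and methanol to outrun the ring A oxygens at the carbene, which the excess of 8, the slow addition of 4 and the bulky, poorly donating OSi(iPr)3 group should secure (the ortho OMe can form only a reversible methyloxonium ylide). It also needs syn diastereoselection from the acid-organised transition state; a minor anti isomer would be removed by chromatography at this stage.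

Step 6
Reactants: 10 (2R,3S)-3-[2,5-bis(benzyloxy)-4-methoxyphenyl]-3-hydroxy-2-methoxy-1-[2,3,4-trimethoxy-6-(triisopropylsilyloxy)phenyl]propan-1-one
Product: 11 (2R,3S)-3-[2,5-bis(benzyloxy)-4-methoxyphenyl]-3-hydroxy-1-(6-hydroxy-2,3,4-trimethoxyphenyl)-2-methoxypropan-1-one
Conditions: Bu4NF, AcOH, THF, 0 °C
Reagents that add atoms: none
Why: Fluoride cleavage of the aryl silyl ether is fast at 0 °C, and the acetic acid buffer keeps the liberated phenoxide protonated, so the aldol should neither undergo retro-aldol cleavage nor epimerise.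

Step 7
Reactants: 11 (2R,3S)-3-[2,5-bis(benzyloxy)-4-methoxyphenyl]-3-hydroxy-1-(6-hydroxy-2,3,4-trimethoxyphenyl)-2-methoxypropan-1-one
Product: 12 (2R,3R)-2-[2,5-bis(benzyloxy)-4-methoxyphenyl]-3,5,6,7-tetramethoxy-2,3-dihydro-4H-chromen-4-one
Conditions: PPh3, DIAD, THF, 0 °C to rt
Reagents that add atoms: none
Why: Intramolecular Mitsunobu etherification, established for closing 2'-hydroxyaryl aldols to flavanones, in which the ring A phenol protonates the betaine and displaces the activated benzylic oxygen in a 6-exo-tet closure (O1–C2) with inversion, turning the 3S carbinol into 2R while the methoxy-bearing carbon is untouched, which should give the 2,3-trans ring C.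

Step 8
Reactants: 12 (2R,3R)-2-[2,5-bis(benzyloxy)-4-methoxyphenyl]-3,5,6,7-tetramethoxy-2,3-dihydro-4H-chromen-4-one
Product: 13 (2R,3R)-2-(2,5-dihydroxy-4-methoxyphenyl)-3,5,6,7-tetramethoxy-2,3-dihydro-4H-chromen-4-one
Conditions: H2 (1 atm), 10% Pd/C, EtOAc, rt
Reagents that add atoms: none
Why: Hydrogenolysis of aryl benzyl ethers over Pd/C at atmospheric pressure is much faster than cleavage of the cyclic benzylic C2–O1 bond or reduction of the aryl ketone, so both phenols should be freed without touching either stereocenter.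

Compound list
1 | 1-(6-hydroxy-2,3,4-trimethoxyphenyl)ethanone | CC(=O)c1c(O)cc(OC)c(OC)c1OC | starting material
2 | 1-[2,3,4-trimethoxy-6-(triisopropylsilyloxy)phenyl]ethanone | CC(=O)c1c(O[Si](C(C)C)(C(C)C)C(C)C)cc(OC)c(OC)c1OC | intermediate
3 | 4,4,4-trifluoro-1-[2,3,4-trimethoxy-6-(triisopropylsilyloxy)phenyl]butane-1,3-dione | O=C(CC(=O)C(F)(F)F)c1c(O[Si](C(C)C)(C(C)C)C(C)C)cc(OC)c(OC)c1OC | intermediate
4 | 2-diazo-1-[2,3,4-trimethoxy-6-(triisopropylsilyloxy)phenyl]ethanone | [N-]=[N+]=CC(=O)c1c(O[Si](C(C)C)(C(C)C)C(C)C)cc(OC)c(OC)c1OC | intermediate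
5 | 2-methoxybenzene-1,4-diol | COc1cc(O)ccc1O | starting material
6 | 1,4-bis(benzyloxy)-2-methoxybenzene | COc1cc(OCc2ccccc2)ccc1OCc1ccccc1 | intermediate
7 | N-[2,5-bis(benzyloxy)-4-methoxybenzylidene]-N-methylmethanaminium chloride | C[N+](C)=Cc1cc(OCc2ccccc2)c(OC)cc1OCc1ccccc1.[Cl-] | intermediate
8 | 2,5-bis(benzyloxy)-4-methoxybenzaldehyde | O=Cc1cc(OCc2ccccc2)c(OC)cc1OCc1ccccc1 | intermediate
9 | methanol | CO | starting material
10 | (2R,3S)-3-[2,5-bis(benzyloxy)-4-methoxyphenyl]-3-hydroxy-2-methoxy-1-[2,3,4-trimethoxy-6-(triisopropylsilyloxy)phenyl]propan-1-one | COc1cc(O[Si](C(C)C)(C(C)C)C(C)C)c(C(=O)[C@H](OC)[C@@H](O)c2cc(OCc3ccccc3)c(OC)cc2OCc2ccccc2)c(OC)c1OC | intermediate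
11 | (2R,3S)-3-[2,5-bis(benzyloxy)-4-methoxyphenyl]-3-hydroxy-1-(6-hydroxy-2,3,4-trimethoxyphenyl)-2-methoxypropan-1-one | COc1cc(O)c(C(=O)[C@H](OC)[C@@H](O)c2cc(OCc3ccccc3)c(OC)cc2OCc2ccccc2)c(OC)c1OC | intermediate
12 | (2R,3R)-2-[2,5-bis(benzyloxy)-4-methoxyphenyl]-3,5,6,7-tetramethoxy-2,3-dihydro-4H-chromen-4-one | COc1cc(OCc2ccccc2)c([C@H]2Oc3cc(OC)c(OC)c(OC)c3C(=O)[C@@H]2OC)cc1OCc1ccccc1 | intermediate
13 | (2R,3R)-2-(2,5-dihydroxy-4-methoxyphenyl)-3,5,6,7-tetramethoxy-2,3-dihydro-4H-chromen-4-one | COc1cc(O)c([C@H]2Oc3cc(OC)c(OC)c(OC)c3C(=O)[C@@H]2OC)cc1O | target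

Total step count: 8
Longest linear sequence: 6 steps (steps 1, 2, 5, 6, 7, 8; the branch through steps 3 and 4 is equally long)

Steps most likely to fail

1. Step 5. The ylide may tautomerise by proton shift before it meets the electron-rich, weakly electrophilic aldehyde. The carbene may also be drained by the neighbouring ring A oxygens, the acid may ionise the benzylic alcohol of the adduct towards methanolysis, and facial discrimination may be poor. The fallback uses known chemistry, sets out from 1 and 8 and returns at 12. Ketone 1 would be protected (NaH, MOMCl, DMF) as 1-[6-(methoxymethoxy)-2,3,4-trimethoxyphenyl]ethanone F1 and condensed with 8 (KOH, EtOH, Claisen–Schmidt) to the chalcone (E)-3-[2,5-bis(benzyloxy)-4-methoxyphenyl]-1-[6-(methoxymethoxy)-2,3,4-trimethoxyphenyl]prop-2-en-1-one F2. Juliá–Colonna epoxidation (poly-L-leucine, urea–H2O2, DBU, THF) should give [(2R,3S)-3-[2,5-bis(benzyloxy)-4-methoxyphenyl]oxiran-2-yl][6-(methoxymethoxy)-2,3,4-trimethoxyphenyl]methanone F3. HCl in MeOH would then remove the acetal and let the freed phenol open the epoxide at the benzylic carbon, giving the trans dihydroflavonol (2R,3R)-2-[2,5-bis(benzyloxy)-4-methoxyphenyl]-3-hydroxy-5,6,7-trimethoxy-2,3-dihydro-4H-chromen-4-one F4. O-methylation of its 3-hydroxyl with Me3OBF4 and 1,8-bis(dimethylamino)naphthalene in CH2Cl2 would give 12.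

2. Step 7. The activated aldol may dehydrate to the α-methoxychalcone (its α-hydrogen is acidic), or the benzylic centre may ionise in part instead of undergoing clean displacement. The fallback runs from 11 to 12 without a new compound and closes the ring by ionisation instead of displacement. Catalytic TsOH in CH2Cl2 at 0 °C would generate the benzylic cation, stabilised by the para methoxy and ortho benzyloxy groups. The ring A phenol would capture it under control of the adjacent methoxy-bearing stereocenter to give the thermodynamically preferred trans isomer 12. The same treatment would convert any cis flavanone into 12 by reversible opening at C2–O1.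

3. Step 2. The silyl group may move from the aryl oxygen to the enolate oxygen, or C-acylation of the enolate beside two ortho substituents may stay incomplete. The fallback runs from 2 to 4. Riley oxidation of 2 (SeO2, dioxane–H2O, 90 °C) would give the arylglyoxal 2-oxo-2-[2,3,4-trimethoxy-6-(triisopropylsilyloxy)phenyl]acetaldehyde F5. Condensation with TsNHNH2 (THF, 0 °C) at the aldehyde carbon would give the tosylhydrazone N'-[(E)-2-oxo-2-[2,3,4-trimethoxy-6-(triisopropylsilyloxy)phenyl]ethylidene]-4-methylbenzenesulfonohydrazide F6. Loss of sulfinate with Et3N in CH2Cl2 at rt (Bamford–Stevens type) would then give 4.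

Further compounds
F1 | step 5 | 1-[6-(methoxymethoxy)-2,3,4-trimethoxyphenyl]ethanone | CC(=O)c1c(OCOC)cc(OC)c(OC)c1OC
F2 | step 5 | (E)-3-[2,5-bis(benzyloxy)-4-methoxyphenyl]-1-[6-(methoxymethoxy)-2,3,4-trimethoxyphenyl]prop-2-en-1-one | COCOc1cc(OC)c(OC)c(OC)c1C(=O)/C=C/c1cc(OCc2ccccc2)c(OC)cc1OCc1ccccc1
F3 | step 5 | [(2R,3S)-3-[2,5-bis(benzyloxy)-4-methoxyphenyl]oxiran-2-yl][6-(methoxymethoxy)-2,3,4-trimethoxyphenyl]methanone | COCOc1cc(OC)c(OC)c(OC)c1C(=O)[C@@H]1O[C@H]1c1cc(OCc2ccccc2)c(OC)cc1OCc1ccccc1
F4 | step 5 | (2R,3R)-2-[2,5-bis(benzyloxy)-4-methoxyphenyl]-3-hydroxy-5,6,7-trimethoxy-2,3-dihydro-4H-chromen-4-one | COc1cc(OCc2ccccc2)c([C@H]2Oc3cc(OC)c(OC)c(OC)c3C(=O)[C@@H]2O)cc1OCc1ccccc1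
F0 | step 7 | none | none
F5 | step 2 | 2-oxo-2-[2,3,4-trimethoxy-6-(triisopropylsilyloxy)phenyl]acetaldehyde | O=CC(=O)c1c(O[Si](C(C)C)(C(C)C)C(C)C)cc(OC)c(OC)c1OC
F6 | step 2 | N'-[(E)-2-oxo-2-[2,3,4-trimethoxy-6-(triisopropylsilyloxy)phenyl]ethylidene]-4-methylbenzenesulfonohydrazide | Cc1ccc(S(=O)(=O)N/N=C/C(=O)c2c(O[Si](C(C)C)(C(C)C)C(C)C)cc(OC)c(OC)c2OC)cc1
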